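**Assumption:** (−)-Epigallocatechin, a commercially sold green-tea catechin, is taken as the chiral starting material; the triazolium salt in step 7 is defined as the antipode that gives the (R)-methine (both are equally available, and the first run settles the choice).

## Retrosynthetic overview

1. Target 17 ⇐ hydrogenolysis of all 17 benzyl ethers and the C8–Br of 16 ⇐ double esterification of diol 14 (flavan 3-OH and side-chain carbinol) with acid 15.
2. 14 ⇐ Felkin–Anh reduction of α,α-diaryl ketone 12. Its CO–CH(Ar)2 bond is the key disconnection: the acyl anion (Breslow intermediate) of aldehyde 11 adds 1,6 to para-quinone methide 7, joining two normally electrophilic carbons.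
3. 7 ⇐ Friedel–Crafts condensation of hydroxy-aldehyde 5 at C6 of 3; 3 ⇐ (−)-epigallocatechin 1 by phenol benzylation and C8 bromination (bromine is a traceless block).
4. 11 ⇐ 1,3,5-tris(benzyloxy)benzene 8 (lithiation, ethylene oxide, oxidation); 5 ⇐ aldehyde 4 (para-debenzylation).
5. No ring is built: rings A, B and C and the 2R,3R centres come from 1, and every other ring from an aromatic starting material.

## Route

Step 1
Reactants: 1 (−)-epigallocatechin
Product: 2 penta-O-benzyl-EGC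
Conditions: BnBr (5.5 equiv), K2CO3 (6 equiv), degassed DMF, N2, 0 °C → rt
Reagents that add atoms: benzyl bromide, BrCc1ccccc1
Why: Williamson etherification with a carbonate base alkylates only the five phenols (the secondary 3-OH is not deprotonated), and the cold, oxygen-free conditions spare the pyrogallol ring and the 2R,3R centres.

Step 2
Reactants: 2 penta-O-benzyl-EGC
Product: 3 8-bromo-penta-O-benzyl-EGC
Conditions: NBS (1.05 equiv), CH2Cl2, −78 °C → rt
Reagents that add atoms: N-bromosuccinimide, O=C1CCC(=O)N1Br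
Why: Electrophilic aromatic bromination goes to C8, the most nucleophilic position of ring A in benzylated flavan-3-ols with a free 3-OH, so that C6 remains the only free activated site and the bromine can be removed in the last step.

Step 3
Reactants: 4 3,4,5-tris(benzyloxy)benzaldehyde
Product: 5 3,5-bis(benzyloxy)-4-hydroxybenzaldehyde
Conditions: MgBr2·OEt2 (1.5 equiv), toluene–Et2O, 80 °C; 1 M HCl
Reagents that add atoms: none
Why: Lewis-acid-mediated regioselective ether cleavage, in which magnesium chelates the twisted, most basic central ether (para to the formyl group, best phenoxide leaving group) and bromide removes its benzyl group by SN2.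

Step 4
Reactants: 3 8-bromo-penta-O-benzyl-EGC; 5 3,5-bis(benzyloxy)-4-hydroxybenzaldehyde
Product: 7 8-bromo-6-{[3,5-bis(benzyloxy)-4-oxocyclohexa-2,5-dien-1-ylidene]methyl}-penta-O-benzyl-EGC (para-quinone methide), via diarylmethanol 6 (not isolated)
Conditions: CF3CO2H (10 equiv), CH2Cl2–(CF3)2CHOH 4:1, 0 °C → rt; aq NaHCO3
Reagents that add atoms: none
Why: Friedel–Crafts hydroxyalkylation at C6 followed by dehydration through the free 4-hydroxyl (the chemistry of the vanillin–flavanol condensation) gives a push–pull quinone methide whose hindered, stabilised methine resists a second arylation and cannot be reached intramolecularly by the 3-OH.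

Step 5
Reactants: 8 1,3,5-tris(benzyloxy)benzene
Product: 10 2-[2,4,6-tris(benzyloxy)phenyl]ethan-1-ol, via aryllithium 9 (not isolated)
Conditions: n-BuLi (1.1 equiv), THF, 0 °C → rt; ethylene oxide, 0 °C → rt; 1 M HCl
Reagents that add atoms: ethylene oxide, C1CO1
Why: Directed ortho-lithiation between two benzyloxy groups (all three ring positions are equivalent) followed by epoxide ring-opening with the aryllithium.

Step 6
Reactants: 10 2-[2,4,6-tris(benzyloxy)phenyl]ethan-1-ol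
Product: 11 2-[2,4,6-tris(benzyloxy)phenyl]acetaldehyde
Conditions: Dess–Martin periodinane (1,1,1-triacetoxy-1,1-dihydro-1,2-benziodoxol-3(1H)-one, 1.2 equiv), CH2Cl2, 0 °C → rt
Reagents that add atoms: none
Why: Dess–Martin oxidation is neutral and fast enough to deliver the enolisable arylacetaldehyde without over-oxidation or aldol condensation.

Step 7
Reactants: 7 para-quinone methide; 11 2-[2,4,6-tris(benzyloxy)phenyl]acetaldehyde (2 equiv)
Product: 13 (1R,2S)-1-[3,5-bis(benzyloxy)-4-hydroxyphenyl]-1-(8-bromo-penta-O-benzyl-EGC-6-yl)-3-[2,4,6-tris(benzyloxy)phenyl]propan-2-ol, via ketone 12 (not isolated)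
Conditions: cis-2-(pentafluorophenyl)-5a,10b-dihydro-4H,6H-indeno[2,1-b][1,2,4]triazolo[4,3-d][1,4]oxazin-2-ium tetrafluoroborate (20 mol%, whichever enantiomer delivers the (R)-methine of 12), i-Pr2NEt (1 equiv), THF, 4 Å MS, 0 °C → rt; then LiBH(s-Bu)3 (6 equiv), −78 °C; AcOH
Reagents that add atoms: none
Why: Proposed new method: the chiral triazolylidene turns 11 into a Breslow intermediate (acyl anion equivalent) that adds 1,6 to the exocyclic carbon of 7 with rearomatisation, the catalyst pocket choosing the face that gives the (R)-methine (closest known reaction types: carbene-catalysed 1,6-addition of aldehydes to para-quinone methides and the asymmetric intermolecular Stetter reaction of enolisable aldehydes), and the cold bulky hydride then reduces the un-isolated ketone under Felkin–Anh control (ring-A aryl anti to hydride) to the (S)-carbinol before the labile α-centre can epimerise.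

Step 8
Reactants: 13 phenol–diol
Product: 14 (1R,2S)-1-(8-bromo-penta-O-benzyl-EGC-6-yl)-1-[3,4,5-tris(benzyloxy)phenyl]-3-[2,4,6-tris(benzyloxy)phenyl]propan-2-ol
Conditions: BnBr (1.5 equiv), K2CO3, DMF, rt
Reagents that add atoms: benzyl bromide, BrCc1ccccc1
Why: Williamson etherification is chemoselective for the phenol (the only hydroxyl deprotonated by carbonate) over the two secondary alcohols, and no epimerisable centre remains.

Step 9
Reactants: 14 fully benzylated diol; 15 3,4,5-tris(benzyloxy)benzoic acid (4 equiv used, two molecules incorporated)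
Product: 16 (1R,2S)-1-[(2R,3R)-8-bromo-octa-O-benzyl-EGCG-6-yl]-1-[3,4,5-tris(benzyloxy)phenyl]-3-[2,4,6-tris(benzyloxy)phenyl]propan-2-yl 3,4,5-tris(benzyloxy)benzoate
Conditions: N,N'-dicyclohexylcarbodiimide (5 equiv), 4-(dimethylamino)pyridine (1 equiv), CH2Cl2, rt → 40 °C
Reagents that add atoms: 3,4,5-tris(benzyloxy)benzoic acid, OC(=O)c1cc(OCc2ccccc2)c(OCc2ccccc2)c(OCc2ccccc2)c1
Why: Steglich esterification through the acylpyridinium ion acylates both secondary hydroxyls (the flavan 3-OH and the side-chain carbinol) on oxygen without breaking either C–O bond, so the 3R and (S) configurations are retained.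

Step 10
Reactants: 16 perbenzylated bromo bis-gallate
Product: 17 CNP0240551.2
Conditions: H2 (1 atm), Pd(OH)2 on carbon (20 wt%), NaOAc (1.5 equiv), THF–MeOH 1:1, rt
Reagents that add atoms: none
Why: Catalytic hydrogenolysis removes all seventeen O-benzyl groups and the C8 bromine (hydrodehalogenation) in one operation, while the two gallate esters, the diarylmethine and the four stereocentres are not touched.

## Compound list

1 | (−)-epigallocatechin, (2R,3R)-2-(3,4,5-trihydroxyphenyl)chromane-3,5,7-triol | O[C@@H]1Cc2c(O)cc(O)cc2O[C@@H]1c1cc(O)c(O)c(O)c1 | starting material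

2 | penta-O-benzyl-EGC, (2R,3R)-5,7-bis(benzyloxy)-2-[3,4,5-tris(benzyloxy)phenyl]chroman-3-ol | O[C@@H]1Cc2c(OCc3ccccc3)cc(OCc3ccccc3)cc2O[C@@H]1c1cc(OCc2ccccc2)c(OCc2ccccc2)c(OCc2ccccc2)c1 | intermediate

3 | 8-bromo-penta-O-benzyl-EGC, (2R,3R)-5,7-bis(benzyloxy)-8-bromo-2-[3,4,5-tris(benzyloxy)phenyl]chroman-3-ol | O[C@@H]1Cc2c(OCc3ccccc3)cc(OCc3ccccc3)c(Br)c2O[C@@H]1c1cc(OCc2ccccc2)c(OCc2ccccc2)c(OCc2ccccc2)c1 | intermediate

4 | 3,4,5-tris(benzyloxy)benzaldehyde | O=Cc1cc(OCc2ccccc2)c(OCc2ccccc2)c(OCc2ccccc2)c1 | starting material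

5 | 3,5-bis(benzyloxy)-4-hydroxybenzaldehyde | O=Cc1cc(OCc2ccccc2)c(O)c(OCc2ccccc2)c1 | intermediate

6 | diarylmethanol: 8-bromo-6-{[3,5-bis(benzyloxy)-4-hydroxyphenyl](hydroxy)methyl}-penta-O-benzyl-EGC (both carbinol epimers, 2R,3R in the flavan) | O[C@@H]1Cc2c(OCc3ccccc3)c(C(O)c3cc(OCc4ccccc4)c(O)c(OCc4ccccc4)c3)c(OCc3ccccc3)c(Br)c2O[C@@H]1c1cc(OCc2ccccc2)c(OCc2ccccc2)c(OCc2ccccc2)c1 | intermediate

7 | para-quinone methide: 8-bromo-6-{[3,5-bis(benzyloxy)-4-oxocyclohexa-2,5-dien-1-ylidene]methyl}-penta-O-benzyl-EGC (2R,3R) | O[C@@H]1Cc2c(OCc3ccccc3)c(C=C3C=C(OCc4ccccc4)C(=O)C(OCc4ccccc4)=C3)c(OCc3ccccc3)c(Br)c2O[C@@H]1c1cc(OCc2ccccc2)c(OCc2ccccc2)c(OCc2ccccc2)c1 | intermediate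

8 | 1,3,5-tris(benzyloxy)benzene | C(Oc1cc(OCc2ccccc2)cc(OCc2ccccc2)c1)c1ccccc1 | starting material

9 | 2,4,6-tris(benzyloxy)phenyllithium | [Li]c1c(OCc2ccccc2)cc(OCc2ccccc2)cc1OCc1ccccc1 | intermediate

10 | 2-[2,4,6-tris(benzyloxy)phenyl]ethan-1-ol | OCCc1c(OCc2ccccc2)cc(OCc2ccccc2)cc1OCc1ccccc1 | intermediate

11 | 2-[2,4,6-tris(benzyloxy)phenyl]acetaldehyde | O=CCc1c(OCc2ccccc2)cc(OCc2ccccc2)cc1OCc1ccccc1 | intermediate

12 | (R)-1-[3,5-bis(benzyloxy)-4-hydroxyphenyl]-1-(8-bromo-penta-O-benzyl-EGC-6-yl)-3-[2,4,6-tris(benzyloxy)phenyl]propan-2-one | O=C(Cc1c(OCc2ccccc2)cc(OCc2ccccc2)cc1OCc1ccccc1)[C@H](c1cc(OCc2ccccc2)c(O)c(OCc2ccccc2)c1)c1c(OCc2ccccc2)c(Br)c2c(c1OCc1ccccc1)C[C@@H](O)[C@@H](c1cc(OCc3ccccc3)c(OCc3ccccc3)c(OCc3ccccc3)c1)O2 | intermediate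

13 | (1R,2S)-1-[3,5-bis(benzyloxy)-4-hydroxyphenyl]-1-(8-bromo-penta-O-benzyl-EGC-6-yl)-3-[2,4,6-tris(benzyloxy)phenyl]propan-2-ol | O[C@@H](Cc1c(OCc2ccccc2)cc(OCc2ccccc2)cc1OCc1ccccc1)[C@H](c1cc(OCc2ccccc2)c(O)c(OCc2ccccc2)c1)c1c(OCc2ccccc2)c(Br)c2c(c1OCc1ccccc1)C[C@@H](O)[C@@H](c1cc(OCc3ccccc3)c(OCc3ccccc3)c(OCc3ccccc3)c1)O2 | intermediate

14 | (1R,2S)-1-(8-bromo-penta-O-benzyl-EGC-6-yl)-1-[3,4,5-tris(benzyloxy)phenyl]-3-[2,4,6-tris(benzyloxy)phenyl]propan-2-ol | O[C@@H](Cc1c(OCc2ccccc2)cc(OCc2ccccc2)cc1OCc1ccccc1)[C@H](c1cc(OCc2ccccc2)c(OCc2ccccc2)c(OCc2ccccc2)c1)c1c(OCc2ccccc2)c(Br)c2c(c1OCc1ccccc1)C[C@@H](O)[C@@H](c1cc(OCc3ccccc3)c(OCc3ccccc3)c(OCc3ccccc3)c1)O2 | intermediate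

15 | 3,4,5-tris(benzyloxy)benzoic acid | OC(=O)c1cc(OCc2ccccc2)c(OCc2ccccc2)c(OCc2ccccc2)c1 | starting material

16 | (1R,2S)-1-[(2R,3R)-8-bromo-octa-O-benzyl-EGCG-6-yl]-1-[3,4,5-tris(benzyloxy)phenyl]-3-[2,4,6-tris(benzyloxy)phenyl]propan-2-yl 3,4,5-tris(benzyloxy)benzoate (the flavan 3-oxygen carries a second 3,4,5-tris(benzyloxy)benzoyl group) | O=C(O[C@@H](Cc1c(OCc2ccccc2)cc(OCc2ccccc2)cc1OCc1ccccc1)[C@H](c1cc(OCc2ccccc2)c(OCc2ccccc2)c(OCc2ccccc2)c1)c1c(OCc2ccccc2)c(Br)c2c(c1OCc1ccccc1)C[C@@H](OC(=O)c1cc(OCc3ccccc3)c(OCc3ccccc3)c(OCc3ccccc3)c1)[C@@H](c1cc(OCc3ccccc3)c(OCc3ccccc3)c(OCc3ccccc3)c1)O2)c1cc(OCc2ccccc2)c(OCc2ccccc2)c(OCc2ccccc2)c1 | intermediate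

17 | CNP0240551.2, (1R,2S)-1-[(2R,3R)-5,7-dihydroxy-3-(3,4,5-trihydroxybenzoyloxy)-2-(3,4,5-trihydroxyphenyl)chroman-6-yl]-1-(3,4,5-trihydroxyphenyl)-3-(2,4,6-trihydroxyphenyl)propan-2-yl 3,4,5-trihydroxybenzoate | O=C(O[C@@H](Cc1c(O)cc(O)cc1O)[C@H](c1cc(O)c(O)c(O)c1)c1c(O)cc2c(c1O)C[C@@H](OC(=O)c1cc(O)c(O)c(O)c1)[C@@H](c1cc(O)c(O)c(O)c1)O2)c1cc(O)c(O)c(O)c1 | target

## Summary and risks

Total step count: 10. Longest linear sequence: 7 steps (1 → 2 → 3 → 7 → 13 → 14 → 16 → 17; steps 1, 2, 4, 7, 8, 9, 10).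

**Most likely to fail, first: step 7.** The hindered quinone methide may react slowly, the carbene may not control the methine, or the hydride may enolise the ketone instead of reducing it. The fallback sets out from 7 and 11 and returns at 14. The 1,6-addition is run with the achiral precatalyst 3-benzyl-5-(2-hydroxyethyl)-4-methylthiazolium chloride and Et3N, and the product is isolated as a mixture of methine epimers, ketone phenol F1. Its phenol is benzylated (BnBr, K2CO3, DMF) to the fully benzylated ketone F2. Both centres are then set together by dynamic kinetic resolution: hydrogenation with RuCl2(xylbinap)(daipen) (matched ligand pair, one antipode chosen by screening), catalytic KOt-Bu, H2 (10 atm), i-PrOH–THF. The base equilibrates the α,α-diaryl centre while the catalyst reduces one epimer, giving 14; no ester is present at this stage to suffer alkoxide exchange.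

**Second: step 4.** The aldehyde may over-arylate to a triarylmethane, or benzyl ethers may be lost in acid. The fallback sets out from 5 (with 3) and returns at 7. Aldehyde 5 is reduced with NaBH4 to 3,5-bis(benzyloxy)-4-hydroxybenzyl alcohol F3. Acid-catalysed Friedel–Crafts benzylation of 3 at C6 with F3 (10 mol% TsOH, CH2Cl2–(CF3)2CHOH) gives 8-bromo-6-[3,5-bis(benzyloxy)-4-hydroxybenzyl]-penta-O-benzyl-EGC F4, which cannot over-arylate at the CH2 oxidation level. Dehydrogenation of this phenol with Ag2O (CH2Cl2, rt) gives 7.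

**Third: step 9.** The flavan 3-OH acylates readily, but the side-chain carbinol is flanked by a benzhydryl group and a 2,6-disubstituted benzyl group, so carbodiimide activation may stall at the N-acylurea and leave a mono-gallate. The fallback sets out from 15 and 14 and returns at 16. It activates the nucleophile rather than the acid: 15 is converted with oxalyl chloride and catalytic DMF into 3,4,5-tris(benzyloxy)benzoyl chloride F5, diol 14 is doubly deprotonated with KN(SiMe3)2 (2.2 equiv, THF, −78 °C), and the dipotassium alkoxide is acylated with F5 (2.5 equiv) to give 16.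

## Further compounds

F1 | step 7 | 1-[3,5-bis(benzyloxy)-4-hydroxyphenyl]-1-(8-bromo-penta-O-benzyl-EGC-6-yl)-3-[2,4,6-tris(benzyloxy)phenyl]propan-2-one, both methine epimers | O=C(Cc1c(OCc2ccccc2)cc(OCc2ccccc2)cc1OCc1ccccc1)C(c1cc(OCc2ccccc2)c(O)c(OCc2ccccc2)c1)c1c(OCc2ccccc2)c(Br)c2c(c1OCc1ccccc1)C[C@@H](O)[C@@H](c1cc(OCc3ccccc3)c(OCc3ccccc3)c(OCc3ccccc3)c1)O2
F2 | step 7 | 1-(8-bromo-penta-O-benzyl-EGC-6-yl)-1-[3,4,5-tris(benzyloxy)phenyl]-3-[2,4,6-tris(benzyloxy)phenyl]propan-2-one, both methine epimers | O=C(Cc1c(OCc2ccccc2)cc(OCc2ccccc2)cc1OCc1ccccc1)C(c1cc(OCc2ccccc2)c(OCc2ccccc2)c(OCc2ccccc2)c1)c1c(OCc2ccccc2)c(Br)c2c(c1OCc1ccccc1)C[C@@H](O)[C@@H](c1cc(OCc3ccccc3)c(OCc3ccccc3)c(OCc3ccccc3)c1)O2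
F3 | step 4 | 3,5-bis(benzyloxy)-4-hydroxybenzyl alcohol | OCc1cc(OCc2ccccc2)c(O)c(OCc2ccccc2)c1
F4 | step 4 | 8-bromo-6-[3,5-bis(benzyloxy)-4-hydroxybenzyl]-penta-O-benzyl-EGC (2R,3R) | O[C@@H]1Cc2c(OCc3ccccc3)c(Cc3cc(OCc4ccccc4)c(O)c(OCc4ccccc4)c3)c(OCc3ccccc3)c(Br)c2O[C@@H]1c1cc(OCc2ccccc2)c(OCc2ccccc2)c(OCc2ccccc2)c1
F5 | step 9 | 3,4,5-tris(benzyloxy)benzoyl chloride | O=C(Cl)c1cc(OCc2ccccc2)c(OCc2ccccc2)c(OCc2ccccc2)c1
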